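(The rate constants belong to no real substance; the rest is arithmetic.)

**The question.** Does the partner stop this flask, and with how much target and catalyst intermediate B?

substrate 0.22 M; partner 0.110 M (fed, over 3.0 min); free catalyst 11 mM; time 20 h; the fed solution adds 1.0 times the starting volume

    substrate + free catalyst → catalyst intermediate A (k1 = 0.506 /M/s)
    catalyst intermediate A ⇌ catalyst intermediate B (K2 = 2.47, k2 = 0.0137 /s)
    catalyst intermediate D → free catalyst + target (k3 = 0.00561 /s)
    partner + catalyst intermediate B → catalyst intermediate C (k4 = 2.37 /M/s)
    catalyst intermediate C → released group + catalyst intermediate D (k5 = 0.0175 /s)

- charges are per starting volume, the dose included; the dosed solution carries all of it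
- the reaction counts as stopped when no species that holds the substrate changes by six tenths of a point or more over the second half of the time
- run time (flask): 20 h

- which holds at 20 h: what has brought the reaction to rest, or that it has not come to rest (all of the substrate has reacted / no working catalyst is left / the partner has run out first / forward and back rates have come level / it is still moving)
- how much target there is at 20 h, in percent of the substrate charged
- how much catalyst intermediate B there is at 20 h, in percent of the substrate charged
- amount of target if the flask were left three thousand times as long, in percent of the substrate charged

**Turned round.** What has to be true for another ending? One way is a flask still moving. The partner charge needs 10.0 turns of the catalyst. As a rough scale I count one half-life of catalyst intermediate D per turn, 2.1 min; that makes 20.6 min, and 20 h is 58.3 times longer. Another way is a flask with no unbound substrate at the end. Each partner consumes one substrate, and each catalyst parked as intermediate A or B holds one. So I subtract both charges from the substrate charge and get 0.0990 M, the spare substrate. That ending needs the spare at zero or below, and this flask stands 45.0% of the substrate charge above zero.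

**My reckoning.** The partner charge is smaller than the substrate charge, so the partner is the limiting reagent and target reaches 50.0%, at 20 h and later. I take intermediates A and B as the resting state, between them holding the catalyst. They relax with a half-life of 0.600 min, shorter than 20 h, so intermediate B keeps 71.2% of the catalyst, or 3.56% of the substrate charged.

**The forecast.** It says the partner has run out first, with target 50% (49.5% to 50%), intermediate B 3.56% (3.4% to 3.7%) and 50% in the long run (49.5% to 50%). Its ground: “Excess substrate then holds all the catalyst”. My figures are the same.

**The result.** The flask gives this ending: the partner has run out first. It holds target 50.0% and intermediate B 3.56%, and left far longer, target 50.0%. At 20.0 h partner stands at 0% and unbound substrate at 45.0%.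

**The neighbour.** The neighbour flask holds 0.044 M of free catalyst. Its spare falls to 0.0660 M, still above zero, or 30.0% of the substrate charge. The same reckoning gives intermediate B 14.2% and target 50.0%. The neighbour flask ends with unbound substrate 30.0%, target 50.0% and intermediate B 14.2%.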